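The route rests on disconnecting the C9–C10 bond of ring B. The target's fully substituted C10, flanked by C5 and C9, and its C8 exocyclic methylene (a ketone in disguise) are served together by one acid-mediated cation–olefin closure. Protonation of a ring A C5=C10 olefin at C5 gives the C10 cation, a C8(Cl)=C9 chloro-olefin traps it through C9, and hydrolysis leaves the C8 ketone. One operation thus closes ring B and sets C5, C9 and C10 of the trans-decalin. The precursor is a ring A cyclohexene ester with C4 already (S), bearing at C5 a (Z)-3-chloro-7-oxooct-3-enyl chain assembled without protecting groups.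

Key step: step 8

Remarks
- Atoms are numbered as in labdanes throughout (ring A = C1–C5 and C10; ring B = C5–C10).
- Naming note: diketone 15 has lost C14, C15 and C17 and is therefore named as a 14,15,17-trinorlabdane.
- Assumption: with D-valine tert-butyl ester under the toluene/HMPA regime, methyl iodide is taken to enter on the face that gives the (S)-keto ester 5. If the sense proves opposite, L-valine tert-butyl ester is used in the same way.

Step 1
Reactants: 1 methyl 2-oxocyclohexane-1-carboxylate; 2 D-valine tert-butyl ester (free base from the commercial hydrochloride)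
Product: 3 methyl 2-{[(2R)-1-tert-butoxy-3-methyl-1-oxobutan-2-yl]amino}cyclohex-1-ene-1-carboxylate
Conditions: BF3·OEt2 (cat.), toluene, reflux, Dean–Stark
Reagents that add atoms: none
Why: Acid-catalysed condensation of the primary amine with the ketone of the β-keto ester, driven by water removal, should give the conjugated, hydrogen-bonded enamino ester (enamine formation); no stereocentre is created and the auxiliary centre is untouched.

Step 2
Reactants: 3 methyl 2-{[(2R)-1-tert-butoxy-3-methyl-1-oxobutan-2-yl]amino}cyclohex-1-ene-1-carboxylate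
Product: 5 methyl (1S)-1-methyl-2-oxocyclohexane-1-carboxylate, via imine 4 (not isolated)
Conditions: LiN(i-Pr)2 (1.2 equiv), toluene, −78 °C; HMPA (1 equiv); MeI, −78 → −40 °C; then 1 M aq. HCl, 0 °C
Reagents that add atoms: iodomethane, CI; water, O
Why: Auxiliary-controlled alkylation of a chiral lithio-enamine: lithium is chelated by the enamine nitrogen and the valine ester carbonyl, in toluene/HMPA MeI enters on the Re face of the nucleophilic ring carbon, which sets the quaternary C4 centre as (S), and mild acid then hydrolyses imine 4 to the ketone and returns the auxiliary.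

Step 3
Reactants: 5 methyl (1S)-1-methyl-2-oxocyclohexane-1-carboxylate
Product: 6 methyl (1S)-1,3-dimethyl-2-oxocyclohexane-1-carboxylate (mixture of C3 epimers)
Conditions: LiN(i-Pr)2 (1.1 equiv), THF, −78 °C; MeI (1.2 equiv), −78 → 0 °C
Reagents that add atoms: iodomethane, CI
Why: Kinetic enolate alkylation: C3 is the only enolisable position, so methylation should occur there without touching the quaternary centre, and the C3 epimer mixture is inconsequential because that carbon becomes sp2 in step 4.

Step 4
Reactants: 6 methyl (1S)-1,3-dimethyl-2-oxocyclohexane-1-carboxylate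
Product: 7 methyl (1S)-1,3-dimethyl-2-{[(trifluoromethyl)sulfonyl]oxy}cyclohex-2-ene-1-carboxylate
Conditions: KN(SiMe3)2, THF, −78 → −20 °C; PhNTf2, −78 °C → rt
Reagents that add atoms: N-phenylbis(trifluoromethanesulfonimide), O=S(=O)(N(c1ccccc1)S(=O)(=O)C(F)(F)F)C(F)(F)F
Why: Enolate O-sulfonylation (enol triflate formation): the ketone can enolise only toward the methyl-bearing C3, so the potassium enolate and PhNTf2 should give a single, tetrasubstituted enol triflate (the future C5=C10 olefin).

Step 5
Reactants: 7 methyl (1S)-1,3-dimethyl-2-{[(trifluoromethyl)sulfonyl]oxy}cyclohex-2-ene-1-carboxylate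
Product: 8 methyl (1S)-2-ethenyl-1,3-dimethylcyclohex-2-ene-1-carboxylate
Conditions: CH2=CHSnBu3, Pd(PPh3)4 (5 mol %), CuCl, LiCl, DMSO, 60 °C
Reagents that add atoms: tributyl(ethenyl)stannane, C=C[Sn](CCCC)(CCCC)CCCC
Why: Stille cross-coupling of an enol triflate with a vinylstannane, run with CuCl/LiCl to speed transmetalation at the congested tetrasubstituted carbon, should replace triflate by vinyl (C6=C7) with the ester and the C4 centre untouched.

Step 6
Reactants: 9 pentane-2,4-dione; 10 1,1,3-trichloroprop-1-ene
Product: 12 6,6-dichlorohex-5-en-2-one, via alkylated diketone 11 (not isolated)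
Conditions: K2CO3, EtOH, reflux
Reagents that add atoms: none
Why: Alkylative ketone synthesis from acetylacetone: carbonate-mediated SN2 C-alkylation at the allylic CH2 of 10 is followed in the same pot by retro-Claisen deacetylation with ethanol, while the vinylic C–Cl bonds are inert to these conditions.

Step 7
Reactants: 8 methyl (1S)-2-ethenyl-1,3-dimethylcyclohex-2-ene-1-carboxylate; 12 6,6-dichlorohex-5-en-2-one
Product: 14 methyl (1S)-2-[(3Z)-3-chloro-7-oxooct-3-en-1-yl]-1,3-dimethylcyclohex-2-ene-1-carboxylate, via alkylborane 13 (not isolated)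
Conditions: 9-BBN (1.1 equiv), THF, rt → 50 °C; then 12, Pd2(dba)3 (2.5 mol %), XantPhos (5 mol %), KF, K3PO4, THF, reflux
Reagents that add atoms: 9-borabicyclo[3.3.1]nonane (9-BBN), C1CC2CCCC(C1)B2 (its boron and carbon atoms are carried only by intermediate 13; product 14 keeps one hydrogen from it)
Why: Hydroboration followed by B-alkyl Suzuki–Miyaura coupling: 9-BBN should add anti-Markovnikov to the monosubstituted vinyl group only, and zerovalent palladium with the wide-bite-angle XantPhos should insert into the less hindered C–Cl bond trans to the alkyl chain of the 1,1-dichloroalkene and stop after one alkylation, which forms C7–C8 and fixes the Z chloro-olefin (C7 and C11 trans) while ketone and ester are tolerated.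

Step 8
Reactants: 14 methyl (1S)-2-[(3Z)-3-chloro-7-oxooct-3-en-1-yl]-1,3-dimethylcyclohex-2-ene-1-carboxylate
Product: 15 methyl 8,13-dioxo-14,15,17-trinorlabdan-19-oate
Conditions: CF3CO2H/CH2Cl2 (1:1), 0 → 20 °C; then H2O, 0 → 20 °C; aq. NaHCO3 work-up; chromatographic removal of diastereomers
Reagents that add atoms: water, O
Why: Reversible protonation of the tetrasubstituted C5=C10 olefin at C5 gives the tertiary C10 cation, which the chloro-olefin attacks through C9 (the carbon remote from chlorine) so that the new C8 cation is stabilised by chlorine lone-pair donation until water turns it into the ketone with loss of HCl; the closest known reaction types are the cationic chloro-olefin annulation to cyclohexanones and the acid-mediated closure of monocyclic ring A olefins of the monocyclofarnesyl type to trans-decalins. Ring B closes in the 6-endo-trig mode, with C8 and C9 both inside the new ring, through a chair transition state. C10 is controlled by that chair, in which the C5–C6 bond and the forming C9–C10 bond are both equatorial on ring A so that H5 and the C10 methyl end trans-diaxial; C5 is fixed in the reversible protonation, because the C5 epimer whose chair keeps the slimmer CO2Me, and not the C4 methyl, axial and syn to the C10 methyl should close faster (Curtin–Hammett selection by the existing C4 centre); C9 is set by the Z chloro-olefin, whose trans C7/C11 arrangement places C11 equatorial, and is backed by acid equilibration next to the new ketone. The step needs protonation of the ring olefin in preference to the chloro-olefin (secured by the deactivating chlorine), attack through C9 and not C8 (secured by chlorine stabilising the C8 cation and by six- over five-membered closure), and face selectivity relative to C4, which rests only on the smaller 1,3-diaxial demand of the ester and is expected to be the weakest control. The C13 ketone and both esters are spectators in cold trifluoroacetic acid, and a short reaction time at or below room temperature should guard against acid aldol closure of the 1,5-diketone.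

Step 9
Reactants: 15 methyl 8,13-dioxo-14,15,17-trinorlabdan-19-oate
Product: 16 15-ethyl 19-methyl (13E)-8-oxo-17-norlabd-13-ene-15,19-dioate
Conditions: (EtO)2P(O)CH2CO2Et, NaH, THF, 0 °C; then 15, 0 °C → rt; chromatographic removal of the Z isomer
Reagents that add atoms: triethyl phosphonoacetate, CCOC(=O)CP(=O)(OCC)OCC
Why: Horner–Wadsworth–Emmons olefination: the phosphonate anion should attack only the unhindered C13 methyl ketone (the C8 carbonyl sits next to the neopentyl-like C9), reversible adduct formation favours the E enoate with the C12 chain trans to the ester, and a preformed anion without excess base limits enolisation of the 1,5-diketone.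

Step 10
Reactants: 16 15-ethyl 19-methyl (13E)-8-oxo-17-norlabd-13-ene-15,19-dioate
Product: 17 15-ethyl 19-methyl (13E)-labda-8(17),13-diene-15,19-dioate
Conditions: Zn, CH2Br2, TiCl4, THF (reagent aged at 0–5 °C); then 16, CH2Cl2, 0 °C → rt
Reagents that add atoms: dibromomethane, BrCBr
Why: Takai–Lombardo methylenation: the non-basic zinc/titanium methylene reagent should convert the hindered, enolisable C8 ketone into the exocyclic C8=C17 olefin without epimerising C9 and without touching the enoate or the C19 ester.

Step 11
Reactants: 17 15-ethyl 19-methyl (13E)-labda-8(17),13-diene-15,19-dioate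
Product: 18 methyl (13E)-15-hydroxylabda-8(17),13-dien-19-oate
Conditions: i-Bu2AlH (2.3 equiv), CH2Cl2, −78 °C; aq. KNaC4H4O6 work-up
Reagents that add atoms: none
Why: Hydride 1,2-reduction of an ester: i-Bu2AlH at −78 °C should reduce the unhindered conjugated ethyl ester to the allylic alcohol with retention of the E geometry, whereas the C19 methyl ester, axial on quaternary C4 and shielded by the C10 methyl, is expected to be inert at this temperature.

Step 12
Reactants: 18 methyl (13E)-15-hydroxylabda-8(17),13-dien-19-oate; 19 hexadecanoyl chloride (palmitoyl chloride)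
Product: 20 methyl (13E)-15-(hexadecanoyloxy)labda-8(17),13-dien-19-oate
Conditions: pyridine, DMAP (cat.), CH2Cl2, 0 °C → rt
Reagents that add atoms: none
Why: DMAP-catalysed O-acylation (nucleophilic catalysis through the acylpyridinium ion) of the unhindered primary allylic alcohol by the acid chloride should give the palmitate without affecting any stereocentre or olefin.

Compound list
1 | methyl 2-oxocyclohexane-1-carboxylate | COC(=O)C1CCCCC1=O | starting material
2 | D-valine tert-butyl ester, tert-butyl (2R)-2-amino-3-methylbutanoate (auxiliary) | CC(C)[C@@H](N)C(=O)OC(C)(C)C | starting material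
3 | methyl 2-{[(2R)-1-tert-butoxy-3-methyl-1-oxobutan-2-yl]amino}cyclohex-1-ene-1-carboxylate | COC(=O)C1=C(N[C@H](C(C)C)C(=O)OC(C)(C)C)CCCC1 | intermediate
4 | methyl (1S)-2-{[(2R)-1-tert-butoxy-3-methyl-1-oxobutan-2-yl]imino}-1-methylcyclohexane-1-carboxylate (not isolated) | CC(C)[C@@H](N=C1CCCC[C@]1(C)C(=O)OC)C(=O)OC(C)(C)C | intermediate
5 | methyl (1S)-1-methyl-2-oxocyclohexane-1-carboxylate | O=C1CCCC[C@]1(C)C(=O)OC | intermediate
6 | methyl (1S)-1,3-dimethyl-2-oxocyclohexane-1-carboxylate (C3 epimer mixture) | O=C1C(C)CCC[C@]1(C)C(=O)OC | intermediate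
7 | methyl (1S)-1,3-dimethyl-2-{[(trifluoromethyl)sulfonyl]oxy}cyclohex-2-ene-1-carboxylate | O=S(=O)(OC1=C(C)CCC[C@]1(C)C(=O)OC)C(F)(F)F | intermediate
8 | methyl (1S)-2-ethenyl-1,3-dimethylcyclohex-2-ene-1-carboxylate | C=CC1=C(C)CCC[C@]1(C)C(=O)OC | intermediate
9 | pentane-2,4-dione | CC(=O)CC(C)=O | starting material
10 | 1,1,3-trichloroprop-1-ene | ClCC=C(Cl)Cl | starting material
11 | 3-(3,3-dichloroprop-2-en-1-yl)pentane-2,4-dione (not isolated) | CC(=O)C(CC=C(Cl)Cl)C(C)=O | intermediate
12 | 6,6-dichlorohex-5-en-2-one | CC(=O)CCC=C(Cl)Cl | intermediate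
13 | methyl (1S)-2-[2-(9-borabicyclo[3.3.1]nonan-9-yl)ethyl]-1,3-dimethylcyclohex-2-ene-1-carboxylate (not isolated) | C1CC2CCCC(C1)B2CCC3=C(C)CCC[C@]3(C)C(=O)OC | intermediate
14 | methyl (1S)-2-[(3Z)-3-chloro-7-oxooct-3-en-1-yl]-1,3-dimethylcyclohex-2-ene-1-carboxylate | CC(=O)CC/C=C(\Cl)CCC1=C(C)CCC[C@]1(C)C(=O)OC | intermediate
15 | methyl 8,13-dioxo-14,15,17-trinorlabdan-19-oate (5α-H, 9α-H, 10β-CH3, 4β-CO2CH3) | O=C1CC[C@@H]2[C@](C)(CCC[C@]2(C)C(=O)OC)[C@H]1CCC(C)=O | intermediate
16 | 15-ethyl 19-methyl (13E)-8-oxo-17-norlabd-13-ene-15,19-dioate | O=C1CC[C@@H]2[C@](C)(CCC[C@]2(C)C(=O)OC)[C@H]1CC/C(C)=C/C(=O)OCC | intermediate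
17 | 15-ethyl 19-methyl (13E)-labda-8(17),13-diene-15,19-dioate | C=C1CC[C@@H]2[C@](C)(CCC[C@]2(C)C(=O)OC)[C@H]1CC/C(C)=C/C(=O)OCC | intermediate
18 | methyl (13E)-15-hydroxylabda-8(17),13-dien-19-oate | C=C1CC[C@@H]2[C@](C)(CCC[C@]2(C)C(=O)OC)[C@H]1CC/C(C)=C/CO | intermediate
19 | hexadecanoyl chloride (palmitoyl chloride) | ClC(=O)CCCCCCCCCCCCCCC | starting material
20 | methyl (13E)-15-(hexadecanoyloxy)labda-8(17),13-dien-19-oate | C=C1CC[C@@H]2[C@](C)(CCC[C@]2(C)C(=O)OC)[C@H]1CC/C(C)=C/COC(=O)CCCCCCCCCCCCCCC | target

Total step count: 12. Longest linear sequence: 11 steps (steps 1–5 and 7–12, from 1 to 20); step 6 supplies the side branch.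

Steps most likely to fail

1. Step 8 (ring B closure). Ring closure may be outrun by proton loss from the C10 cation to isomeric ring A olefins, by capture of the cation by the ester oxygen, or by protonation of the chloro-olefin itself. The two faces of the ring A olefin may also be poorly differentiated by C4. The fallback sets out from triflate 7 and returns at diketone 15, replacing the chloro-olefin by a β-keto ester enol as the terminating nucleophile under SnCl4.
 - Negishi coupling of 7 with commercial BrZnCH2CH2CO2Et (PdCl2(dppf), THF, 50 °C) should give methyl (1S)-2-(3-ethoxy-3-oxopropyl)-1,3-dimethylcyclohex-2-ene-1-carboxylate F1.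
 - Crossed Claisen condensation with the lithium enolate of allyl acetate (LiN(i-Pr)2, THF, −78 °C), which should select the unhindered ethyl ester over the ring ester, should give methyl (1S)-1,3-dimethyl-2-[3,5-dioxo-5-(prop-2-en-1-yloxy)pentyl]cyclohex-2-ene-1-carboxylate F2.
 - SnCl4 in CH2Cl2 at 0 °C should close ring B to 19-methyl 11-prop-2-en-1-yl 8-oxo-12,13,14,15,16,17-hexanorlabdane-11,19-dioate F3.
 - Michael addition to but-3-en-2-one (cat. K2CO3, acetone) should give 19-methyl 11-prop-2-en-1-yl 8-oxo-9-(3-oxobutyl)-12,13,14,15,16,17-hexanorlabdane-11,19-dioate F4.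
 - Palladium-catalysed deallylative decarboxylation (Pd(OAc)2, PPh3, HCO2H, Et3N, THF) should then deliver 15, with C9 settling chain-equatorial.

2. Step 9 (olefination at C13). Base-induced enolisation may lead to intramolecular aldol closure between the C13 and C8 carbonyl units before olefination, and E/Z discrimination at the methyl ketone may be incomplete. The fallback sets out from diketone 15 and returns at diester 17, separating the two carbonyl groups before any base is used.
 - Selective ketalisation of the unhindered C13 ketone (ethylene glycol, PPTS, benzene, Dean–Stark) should give methyl 13,13-(ethane-1,2-diyldioxy)-8-oxo-14,15,17-trinorlabdan-19-oate F5.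
 - Wittig methylenation at C8 (Ph3PCH3Br, KOt-Bu, toluene, 80 °C) should give methyl 13,13-(ethane-1,2-diyldioxy)-14,15-dinorlabd-8(17)-en-19-oate F6.
 - Mild hydrolysis (PPTS, acetone/H2O) should free methyl 13-oxo-14,15-dinorlabd-8(17)-en-19-oate F7.
 - The Horner–Wadsworth–Emmons reaction of step 9, now on a mono-ketone, should give 17. This detour also bypasses step 10.

3. Step 7 (hydroboration and mono-alkylation). Hydroboration of the hindered, twisted diene may be slow, and in the coupling the transmetalation of the congested homoallylic borane may lag, so that a second alkylation or reduction of the C–Cl bond competes. The fallback sets out from diene 8 and returns at precursor 14, using an isolated iodide and its zinc reagent in place of the borane.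
 - Hydroboration as in step 7 to 13, followed by oxidation (NaBO3·4H2O, THF/H2O), should give methyl (1S)-2-(2-hydroxyethyl)-1,3-dimethylcyclohex-2-ene-1-carboxylate F8.
 - Appel iodination (I2, PPh3, imidazole, CH2Cl2, 0 °C) should give methyl (1S)-2-(2-iodoethyl)-1,3-dimethylcyclohex-2-ene-1-carboxylate F9.
 - Zinc insertion (Zn dust, LiCl, THF) should give {2-[(6S)-6-(methoxycarbonyl)-2,6-dimethylcyclohex-1-en-1-yl]ethyl}zinc iodide F10.
 - Negishi trans-selective mono-alkylation of 12 (PdCl2(DPEphos), DMF, rt) should give 14.

Further compounds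
F1 | step 8 | methyl (1S)-2-(3-ethoxy-3-oxopropyl)-1,3-dimethylcyclohex-2-ene-1-carboxylate | CCOC(=O)CCC1=C(C)CCC[C@]1(C)C(=O)OC
F2 | step 8 | methyl (1S)-1,3-dimethyl-2-[3,5-dioxo-5-(prop-2-en-1-yloxy)pentyl]cyclohex-2-ene-1-carboxylate | C=CCOC(=O)CC(=O)CCC1=C(C)CCC[C@]1(C)C(=O)OC
F3 | step 8 | 19-methyl 11-prop-2-en-1-yl 8-oxo-12,13,14,15,16,17-hexanorlabdane-11,19-dioate | O=C1CC[C@@H]2[C@](C)(CCC[C@]2(C)C(=O)OC)[C@H]1C(=O)OCC=C
F4 | step 8 | 19-methyl 11-prop-2-en-1-yl 8-oxo-9-(3-oxobutyl)-12,13,14,15,16,17-hexanorlabdane-11,19-dioate (C9 configuration inconsequential) | O=C1CC[C@@H]2[C@](C)(CCC[C@]2(C)C(=O)OC)C1(CCC(C)=O)C(=O)OCC=C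
F5 | step 9 | methyl 13,13-(ethane-1,2-diyldioxy)-8-oxo-14,15,17-trinorlabdan-19-oate | O=C1CC[C@@H]2[C@](C)(CCC[C@]2(C)C(=O)OC)[C@H]1CCC3(C)OCCO3
F6 | step 9 | methyl 13,13-(ethane-1,2-diyldioxy)-14,15-dinorlabd-8(17)-en-19-oate | C=C1CC[C@@H]2[C@](C)(CCC[C@]2(C)C(=O)OC)[C@H]1CCC3(C)OCCO3
F7 | step 9 | methyl 13-oxo-14,15-dinorlabd-8(17)-en-19-oate | C=C1CC[C@@H]2[C@](C)(CCC[C@]2(C)C(=O)OC)[C@H]1CCC(C)=O
F8 | step 7 | methyl (1S)-2-(2-hydroxyethyl)-1,3-dimethylcyclohex-2-ene-1-carboxylate | OCCC1=C(C)CCC[C@]1(C)C(=O)OC
F9 | step 7 | methyl (1S)-2-(2-iodoethyl)-1,3-dimethylcyclohex-2-ene-1-carboxylate | ICCC1=C(C)CCC[C@]1(C)C(=O)OC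
F10 | step 7 | {2-[(6S)-6-(methoxycarbonyl)-2,6-dimethylcyclohex-1-en-1-yl]ethyl}zinc iodide | I[Zn]CCC1=C(C)CCC[C@]1(C)C(=O)OC
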